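Remark on the chemistry: the stereodescriptor in the target SMILES corresponds to (2S) at C2, and the route is planned for that enantiomer.

## Analysis of the target

Monotesone A is a flavanone: a 2,3-dihydrochromen-4-one whose benzo ring (ring A) carries hydroxyls at C5 and C7 and whose heterocycle (ring C) carries at C2 a 3-hydroxy-4-(3-methylbut-2-enyloxy)phenyl group (ring B). C2 is the only stereocentre and is S; with no second centre to relay from, its configuration has to come from a reagent or a catalyst. This carbon is a benzylic ether, β to the C4 ketone and para to an alkoxy group, so it can be scrambled by ring opening or by ionisation and is best set late and under mild conditions. The prenyl aryl ether is the second sensitive element: Lewis and Brønsted acids cleave it, its alkene rules out hydrogenolytic deprotection, and it is a chromophore in its own right. Four phenolic oxygens have to be told apart, and only O4' is alkylated. The difficulty is that the usual way to the C4–C4a aryl ketone bond, an acid-mediated acylation of ring A, is closed by this acid lability. The plan rests on the phloroglucinol pattern of ring A: before acylation its three oxygens are equivalent and so are its three unsubstituted carbons (the future C4a, C6 and C8), so an acyl group parked on any ring A oxygen can be moved to a neighbouring or to the opposite carbon and still give the C4–C4a bond.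

## Retrosynthetic reasoning

**O1–C2.** The last bond made is O1–C2. Cutting it gives the open-chain hydroxy ketone 15, in which the future C2 is an R-configured benzylic alcohol and the nucleophile is either of the two equivalent ortho hydroxyls of ring A. The forward reaction is an intramolecular Mitsunobu etherification, a 6-exo-tet displacement with inversion, so 3R in 15 becomes 2S in 16. The cut is made here because the stereocentre then derives from a carbinol that can be made in high enantiopurity, and because the sensitive flavanone meets no further reagent.

**Silyl groups.** 15 comes from 14 by removal of all four silyl groups in one operation. Silyl ethers are used throughout because their cleavage touches neither the alkene nor the prenyl ether.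

**C4–C4a.** The aryl ketone bond of 14 is cut to the aryl ester 13. This turns a difficult C-acylation into an easy O-acylation followed by an oxygen-to-carbon acyl shift under light. The forward step has to break the aryl O–acyl bond and re-attach the acyl group at a ring carbon without acid. Because of the symmetry of ring A, attachment at either ortho carbon gives 14, and even attachment at the para carbon forms the same C4–C4a bond.

**Ester C–O.** 13 is cut at the ester oxygen into the acid 12 and the phenol 2, which are joined by a neutral coupling. 2 comes from 1 by silylation of two of its three equivalent hydroxyls.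

**Protecting-group timing.** 12 is traced through the silyl ester 11 to the dihydroxy acid 10, and this to the hydroxy ester 9. The ester is hydrolysed before the final silyl groups go on, because an aryl silyl ether does not survive ester saponification. The aryl silyl group of 9 is therefore allowed to fall in the same operation, and both hydroxyls are silylated afterwards.

**C3 stereocentre.** 9 comes from the β-keto ester 8 by asymmetric transfer hydrogenation of the aryl ketone. This is the only stereo-determining step of the route, and it is made deliberately on a simple substrate.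

**Cα–C(carbonyl).** 8 is cut between the ketone carbon and the methylene into the aldehyde 6 and the diazo ester 7, joined by a Roskamp homologation. This adds the two-carbon unit in one step at the correct oxidation level.

**Ring B ether.** 6 comes from 5 by silylation, and 5 from 3 and 4 by alkylation of the more acidic 4-hydroxyl. The prenyl group is thus placed on the right oxygen at the very start, when only two phenols have to be distinguished.

## Alternatives that were turned down

Alternative 1: The C2–C3 bond is cut and ring C is closed by carbene insertion. The diazoketone A1, 2-diazo-1-[2-{[3-(tert-butyldimethylsilyloxy)-4-(3-methylbut-2-enyloxy)phenyl]methoxy}-4,6-bis(triisopropylsilyloxy)phenyl]ethanone, would be decomposed by a chiral dirhodium carboxylate such as Rh2(PTTL)4, of the handedness that delivers the 2S product. The carbenoid carbon would insert into one of the enantiotopic benzylic C–H bonds of the O–CH2 group to give the protected flavanone A2.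

- In favour: ring C and the stereocentre arise in a single catalytic C–C bond formation. The configuration does not depend on a substitution at an ionisable benzylic carbon; on this point it is stronger than the chosen route.
- Against: the electrophilic carbenoid has other partners in this molecule. The adjacent ether oxygen can form an oxonium ylide, and a 1,2-benzyl shift then gives a five-membered ring ketone in place of ring C. The prenyl alkene and the electron-rich rings are also open to attack. Enantioselectivity in six-membered closures of this kind is usually moderate.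
- Step economy: A1 needs a ring A in which one ortho oxygen is benzylated and the other two are silylated, so the symmetry of ring A has to be broken early by protecting-group work. A1 also needs diazomethane chemistry. The step count would not be lower.
- In its place the chosen route offers a stereocentre from a well-precedented ketone reduction, and a ring A whose symmetry is used instead of fought.

Alternative 2: The C2–C1' bond is cut. The chromone A3, 5,7-bis(tert-butyldimethylsilyloxy)chromen-4-one, would take up the arylboronic acid A4, [3-(tert-butyldimethylsilyloxy)-4-(3-methylbut-2-enyloxy)phenyl]boronic acid, in a conjugate addition. The catalyst would be cationic divalent palladium, for example Pd(OCOCF3)2 with a chiral pyridine–oxazoline ligand, and the product the tris-silylated flavanone A5.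

- In favour: it is the most convergent plan and clearly the shortest. Only a desilylation follows the key step, and on step economy it is stronger than the chosen route.
- Against: A3 is a vinylogous ester deactivated by two donor oxygens, and its C5 substituent crowds the carbonyl. A4 is electron-rich and prone to protodeboronation in the aqueous, slightly acidic medium. The prenyl alkene is a ligand and a substrate for electrophilic divalent palladium. The aryl silyl ethers and the product, which can open and reclose, are exposed to heat and acid.
- Reactivity and enantioselectivity would both hang on one step with a poorly matched substrate. In the chosen route the risky step carries no stereochemical consequence, and the enantioselective step is insensitive to the electronics of ring A. That is what it offers in exchange for its greater length.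

Alternative 3: The O1–C2 bond is cut intermolecularly. The phenol A6, 1-[2-hydroxy-4,6-bis(tert-butyldimethylsilyloxy)phenyl]ethanone, would be coupled with the cinnamyl carbonate A7, methyl (E)-3-[3-(tert-butyldimethylsilyloxy)-4-(3-methylbut-2-enyloxy)phenyl]prop-2-enyl carbonate. With [Ir(cod)Cl]2 and a chiral phosphoramidite this should give the branched ether A8. Ring C would then be closed by enol silylation of the acetyl group, ring-closing metathesis with the vinyl group and hydrolysis.

- In favour: the C–O stereocentre is set by the catalyst and not by substitution at a preformed carbinol, and both fragments are short to make.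
- Against: A6 is a chelated, delocalised and hindered ortho-acyl phenoxide, and so a poor nucleophile for this reaction. A8 is an allylic and para-alkoxybenzylic aryl ether that can re-ionise on the metal, with loss of enantiopurity and drift to the linear isomer, and it can undergo Claisen rearrangement. Three further steps are needed to close the ring, and the metathesis catalyst meets the prenyl alkene.
- The chosen route makes the same O1–C2 bond intramolecularly, with the entropic help of a six-membered closure, and never passes through a free branched allylic aryl ether. The overall step count is about the same.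

Key step: step 9

## Route

Step 1
Reactants: 1 phloroglucinol (benzene-1,3,5-triol)
Product: 2 3,5-bis(tert-butyldimethylsilyloxy)phenol
Conditions: TBSCl (2.0 equiv), imidazole, DMF, 0 °C to rt; chromatography
Reagents that add atoms: tert-butyldimethylsilyl chloride, CC(C)(C)[Si](C)(C)Cl
Why: Statistical O-silylation of a triol with three equivalent hydroxyls, so only the degree of silylation has to be separated; under- and over-silylated material can be recycled.

Step 2
Reactants: 3 3,4-dihydroxybenzaldehyde; 4 prenyl bromide (1-bromo-3-methylbut-2-ene)
Product: 5 3-hydroxy-4-(3-methylbut-2-enyloxy)benzaldehyde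
Conditions: NaHCO3 (1.5 equiv), DMF, 40 °C
Reagents that add atoms: none
Why: Williamson etherification; the 4-hydroxyl, para to the formyl group, is much more acidic than the 3-hydroxyl, so the weak base ionises only it and the allylic bromide alkylates that oxygen.

Step 3
Reactants: 5 3-hydroxy-4-(3-methylbut-2-enyloxy)benzaldehyde
Product: 6 3-(tert-butyldimethylsilyloxy)-4-(3-methylbut-2-enyloxy)benzaldehyde
Conditions: TBSCl, imidazole, CH2Cl2, rt
Reagents that add atoms: tert-butyldimethylsilyl chloride, CC(C)(C)[Si](C)(C)Cl
Why: Standard imidazole-promoted silylation of a phenol; it keeps the free phenol away from the Lewis acid and the diazo ester of the next step.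

Step 4
Reactants: 6 3-(tert-butyldimethylsilyloxy)-4-(3-methylbut-2-enyloxy)benzaldehyde; 7 ethyl diazoacetate
Product: 8 ethyl 3-[3-(tert-butyldimethylsilyloxy)-4-(3-methylbut-2-enyloxy)phenyl]-3-oxopropanoate
Conditions: SnCl2 (20 mol%), CH2Cl2, rt
Reagents that add atoms: none
Why: Roskamp homologation; the diazo carbon adds to the tin-activated aldehyde, and a 1,2-hydride shift with loss of dinitrogen gives the β-keto ester. SnCl2 is mild towards the prenyl and silyl ethers and forms no metal carbene, so the alkene is not cyclopropanated.

Step 5
Reactants: 8 ethyl 3-[3-(tert-butyldimethylsilyloxy)-4-(3-methylbut-2-enyloxy)phenyl]-3-oxopropanoate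
Product: 9 ethyl (3R)-3-[3-(tert-butyldimethylsilyloxy)-4-(3-methylbut-2-enyloxy)phenyl]-3-hydroxypropanoate
Conditions: RuCl[(R,R)-TsDPEN](p-cymene) (1 mol%), HCO2H–Et3N (5:2), CH2Cl2, 30 °C
Reagents that add atoms: none
Why: Noyori asymmetric transfer hydrogenation of an aryl ketone; the contact between the p-cymene ligand and the substrate aryl group fixes the face, so the (R,R) ligand should give the R carbinol, as with acetophenone (aryl outranks the CH2CO2Et arm). The isolated trisubstituted alkene and the ester are not reduced.

Step 6
Reactants: 9 ethyl (3R)-3-[3-(tert-butyldimethylsilyloxy)-4-(3-methylbut-2-enyloxy)phenyl]-3-hydroxypropanoate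
Product: 10 (3R)-3-hydroxy-3-[3-hydroxy-4-(3-methylbut-2-enyloxy)phenyl]propanoic acid
Conditions: LiOH (4 equiv), THF–H2O, 0 °C to rt; then 1 M HCl to pH 4, 0 °C
Reagents that add atoms: lithium hydroxide, [Li+].[OH-]
Why: Saponification; hydroxide also cleaves the base-labile aryl silyl ether, which is accepted here on purpose. The carbinol carbon bears no acidic hydrogen and keeps its configuration.

Step 7
Reactants: 10 (3R)-3-hydroxy-3-[3-hydroxy-4-(3-methylbut-2-enyloxy)phenyl]propanoic acid
Product: 12 (3R)-3-(tert-butyldimethylsilyloxy)-3-[3-(tert-butyldimethylsilyloxy)-4-(3-methylbut-2-enyloxy)phenyl]propanoic acid, via tris-silylated silyl ester 11 (not isolated)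
Conditions: TBSCl (4 equiv), imidazole, DMF, rt; then K2CO3, THF–H2O, 0 °C, short; 1 M HCl to pH 4, 0 °C
Reagents that add atoms: tert-butyldimethylsilyl chloride, CC(C)(C)[Si](C)(C)Cl
Why: Exhaustive silylation of the phenol, the secondary alcohol and the acid, followed by selective hydrolysis of the silyl ester. Carboxylate is by far the best leaving group on silicon, so brief cold aqueous carbonate should leave the aryl and alkyl silyl ethers in place.

Step 8
Reactants: 12 (3R)-3-(tert-butyldimethylsilyloxy)-3-[3-(tert-butyldimethylsilyloxy)-4-(3-methylbut-2-enyloxy)phenyl]propanoic acid; 2 3,5-bis(tert-butyldimethylsilyloxy)phenol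
Product: 13 3,5-bis(tert-butyldimethylsilyloxy)phenyl (3R)-3-(tert-butyldimethylsilyloxy)-3-[3-(tert-butyldimethylsilyloxy)-4-(3-methylbut-2-enyloxy)phenyl]propanoate
Conditions: DCC, DMAP (0.2 equiv), CH2Cl2, 0 °C to rt
Reagents that add atoms: none
Why: Steglich esterification; carbodiimide activation with DMAP catalysis acylates phenols under neutral conditions that spare the β-silyloxy group and the prenyl ether.

Step 9
Reactants: 13 3,5-bis(tert-butyldimethylsilyloxy)phenyl (3R)-3-(tert-butyldimethylsilyloxy)-3-[3-(tert-butyldimethylsilyloxy)-4-(3-methylbut-2-enyloxy)phenyl]propanoate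
Product: 14 (3R)-3-(tert-butyldimethylsilyloxy)-1-[2-hydroxy-4,6-bis(tert-butyldimethylsilyloxy)phenyl]-3-[3-(tert-butyldimethylsilyloxy)-4-(3-methylbut-2-enyloxy)phenyl]propan-1-one
Conditions: hν (254 nm, low-pressure Hg lamp, quartz flow reactor), degassed cyclohexane, about 5 mM, 20 °C, partial conversion with recovery of 13; chromatography
Reagents that add atoms: none
Why: Light absorbed by the aryl ester populates its singlet excited state, from which the aryl O–acyl bond breaks homolytically to a phenoxyl/acyl radical pair held in the solvent cage; recombination at a ring carbon and re-aromatisation by tautomerisation give the hydroxyaryl ketone and with it the C4–C4a bond. The closest known reaction type is the photo-Fries rearrangement of aryl alkanoates to ortho- and para-hydroxyaryl ketones. No ring is closed and no stereocentre is made; the 3R carbinol carbon lies two atoms from the acyl radical centre and should pass through unchanged. The selectivity wanted is recombination at an ortho carbon, which should be favoured because each ortho carbon lies next to the oxyl oxygen and has only one silyloxy neighbour whereas the para carbon sits between two; 14, with its chelated hydroxyl, should be the least polar ketone and is isolated by chromatography, and by the symmetry of ring A even para recombination forms the same C4–C4a bond. Also needed is recombination inside the cage ahead of escape and decarbonylation: the acyl radical could lose CO only to an unstabilised primary alkyl radical, which is slow on the time scale of cage recombination, and a dilute, oxygen-free hydrocarbon medium supports the cage. The remaining need is chemoselectivity between two chromophores, because the prenyl aryl ether of ring B also absorbs at 254 nm and can undergo photo-Claisen homolysis; nothing in 13 excludes this, so the irradiation is run in flow to partial conversion and unchanged 13 is recycled. Once formed, 14 is protected from further photochemistry, because its hydrogen-bonded hydroxy ketone is the lowest-lying chromophore and sheds excitation by excited-state proton transfer. The medium stays neutral, so neither the prenyl ether nor the para-alkoxybenzylic silyl ether is ionised.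

Step 10
Reactants: 14 (3R)-3-(tert-butyldimethylsilyloxy)-1-[2-hydroxy-4,6-bis(tert-butyldimethylsilyloxy)phenyl]-3-[3-(tert-butyldimethylsilyloxy)-4-(3-methylbut-2-enyloxy)phenyl]propan-1-one
Product: 15 (3R)-3-hydroxy-3-[3-hydroxy-4-(3-methylbut-2-enyloxy)phenyl]-1-(2,4,6-trihydroxyphenyl)propan-1-one
Conditions: HF·pyridine, excess pyridine, THF, 0 °C to rt
Reagents that add atoms: none
Why: Buffered HF·pyridine cleaves all four Si–O bonds by attack of fluoride at silicon, without ionising the benzylic C–O bond or the prenyl ether. The product is a symmetric 2,4,6-trihydroxyphenyl ketone, so both ortho hydroxyls are available for the ring closure.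

Step 11
Reactants: 15 (3R)-3-hydroxy-3-[3-hydroxy-4-(3-methylbut-2-enyloxy)phenyl]-1-(2,4,6-trihydroxyphenyl)propan-1-one
Product: 16 monotesone A, (2S)-5,7-dihydroxy-2-[3-hydroxy-4-(3-methylbut-2-enyloxy)phenyl]-2,3-dihydrochromen-4-one
Conditions: PPh3, DIAD, THF, 0.01 M, −20 to 0 °C
Reagents that add atoms: none
Why: Intramolecular Mitsunobu etherification; the phosphine–azodicarboxylate pair activates the benzylic hydroxyl, and an ortho phenolic oxygen displaces it in a 6-exo-tet SN2 closure with inversion, so 3R becomes 2S. High dilution and low temperature favour ring closure over intermolecular alkylation of the other phenols and over ionisation of the para-alkoxybenzylic carbon.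

## Compound list

1 | phloroglucinol (benzene-1,3,5-triol) | Oc1cc(O)cc(O)c1 | starting material
2 | 3,5-bis(tert-butyldimethylsilyloxy)phenol | Oc1cc(O[Si](C)(C)C(C)(C)C)cc(O[Si](C)(C)C(C)(C)C)c1 | intermediate
3 | 3,4-dihydroxybenzaldehyde | O=Cc1ccc(O)c(O)c1 | starting material
4 | prenyl bromide (1-bromo-3-methylbut-2-ene) | CC(C)=CCBr | starting material
5 | 3-hydroxy-4-(3-methylbut-2-enyloxy)benzaldehyde | CC(C)=CCOc1ccc(C=O)cc1O | intermediate
6 | 3-(tert-butyldimethylsilyloxy)-4-(3-methylbut-2-enyloxy)benzaldehyde | CC(C)=CCOc1ccc(C=O)cc1O[Si](C)(C)C(C)(C)C | intermediate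
7 | ethyl diazoacetate | CCOC(=O)C=[N+]=[N-] | starting material
8 | ethyl 3-[3-(tert-butyldimethylsilyloxy)-4-(3-methylbut-2-enyloxy)phenyl]-3-oxopropanoate | CCOC(=O)CC(=O)c1ccc(OCC=C(C)C)c(O[Si](C)(C)C(C)(C)C)c1 | intermediate
9 | ethyl (3R)-3-[3-(tert-butyldimethylsilyloxy)-4-(3-methylbut-2-enyloxy)phenyl]-3-hydroxypropanoate | CC(C)=CCOc1ccc([C@@H](CC(=O)OCC)O)cc1O[Si](C)(C)C(C)(C)C | intermediate
10 | (3R)-3-hydroxy-3-[3-hydroxy-4-(3-methylbut-2-enyloxy)phenyl]propanoic acid | CC(C)=CCOc1ccc([C@@H](CC(=O)O)O)cc1O | intermediate
11 | tert-butyldimethylsilyl (3R)-3-(tert-butyldimethylsilyloxy)-3-[3-(tert-butyldimethylsilyloxy)-4-(3-methylbut-2-enyloxy)phenyl]propanoate | CC(C)=CCOc1ccc([C@@H](CC(=O)O[Si](C)(C)C(C)(C)C)O[Si](C)(C)C(C)(C)C)cc1O[Si](C)(C)C(C)(C)C | intermediate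
12 | (3R)-3-(tert-butyldimethylsilyloxy)-3-[3-(tert-butyldimethylsilyloxy)-4-(3-methylbut-2-enyloxy)phenyl]propanoic acid | CC(C)=CCOc1ccc([C@@H](CC(=O)O)O[Si](C)(C)C(C)(C)C)cc1O[Si](C)(C)C(C)(C)C | intermediate
13 | 3,5-bis(tert-butyldimethylsilyloxy)phenyl (3R)-3-(tert-butyldimethylsilyloxy)-3-[3-(tert-butyldimethylsilyloxy)-4-(3-methylbut-2-enyloxy)phenyl]propanoate | CC(C)=CCOc1ccc([C@@H](CC(=O)Oc2cc(O[Si](C)(C)C(C)(C)C)cc(O[Si](C)(C)C(C)(C)C)c2)O[Si](C)(C)C(C)(C)C)cc1O[Si](C)(C)C(C)(C)C | intermediate
14 | (3R)-3-(tert-butyldimethylsilyloxy)-1-[2-hydroxy-4,6-bis(tert-butyldimethylsilyloxy)phenyl]-3-[3-(tert-butyldimethylsilyloxy)-4-(3-methylbut-2-enyloxy)phenyl]propan-1-one | CC(C)=CCOc1ccc([C@@H](CC(=O)c2c(O)cc(O[Si](C)(C)C(C)(C)C)cc2O[Si](C)(C)C(C)(C)C)O[Si](C)(C)C(C)(C)C)cc1O[Si](C)(C)C(C)(C)C | intermediate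
15 | (3R)-3-hydroxy-3-[3-hydroxy-4-(3-methylbut-2-enyloxy)phenyl]-1-(2,4,6-trihydroxyphenyl)propan-1-one | CC(C)=CCOc1ccc([C@@H](CC(=O)c2c(O)cc(O)cc2O)O)cc1O | intermediate
16 | monotesone A, (2S)-5,7-dihydroxy-2-[3-hydroxy-4-(3-methylbut-2-enyloxy)phenyl]-2,3-dihydrochromen-4-one | CC(C)=CCOc1ccc([C@@H]2CC(=O)c3c(O)cc(O)cc3O2)cc1O | target

## Step count and risk

Total step count: 11 steps.

Longest linear sequence: 10 steps (steps 2 to 11, from 3 to 16). Step 1 is a one-step branch that joins at step 8.

Steps least certain to work:

**Step 9 (key step).** The most likely failure is competing photochemistry of the second chromophore. Ring B absorbs at the wavelength used and is the lower-energy chromophore, so excitation can end up there and break the aryl O–prenyl bond (photo-Claisen migration or loss of the prenyl group) in place of the ester O–acyl bond. Escape of the radical pair from the solvent cage and recombination at the para carbon would lower the return of 14 further. Para recombination is the lesser problem, because it is recoverable. The para-shift ketone (3R)-3-(tert-butyldimethylsilyloxy)-1-[4-hydroxy-2,6-bis(tert-butyldimethylsilyloxy)phenyl]-3-[3-(tert-butyldimethylsilyloxy)-4-(3-methylbut-2-enyloxy)phenyl]propan-1-one F1 would be set aside from the photolysate of 13 and desilylated under the conditions of step 10, and so meets the route again at 15.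

The fallback for the step itself replaces light by an anionic acyl shift and sets out from 2 and 12.
- Bromination of 2 with NBS and catalytic i-Pr2NH in CH2Cl2 at low temperature should go ortho to the free hydroxyl, since the para carbon is flanked by two silyloxy groups. It gives 2-bromo-3,5-bis(tert-butyldimethylsilyloxy)phenol F2.
- Coupling of F2 with 12 (DCC, DMAP) gives 2-bromo-3,5-bis(tert-butyldimethylsilyloxy)phenyl (3R)-3-(tert-butyldimethylsilyloxy)-3-[3-(tert-butyldimethylsilyloxy)-4-(3-methylbut-2-enyloxy)phenyl]propanoate F3.
- Treating F3 with t-BuLi (2 equiv) in THF at −100 °C brings about bromine–lithium exchange, and the ortho-lithiated aryl ester transfers its acyl group from oxygen to carbon (a halogen–metal-exchange-triggered anionic Fries rearrangement). After a mild proton quench this gives the ortho ketone, and the route is rejoined at 14.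

**Step 11.** The activated carbinol is benzylic and para to an alkoxy group. Ionisation before displacement, or β-elimination towards the enone followed by reclosure without facial control, would erode the enantiopurity at C2. The fallback sets out from 15 and moves the stereocontrol to an enzyme. Strong aqueous KOH dehydrates 15 to the chalcone phenolate, and cold acidification gives (E)-3-[3-hydroxy-4-(3-methylbut-2-enyloxy)phenyl]-1-(2,4,6-trihydroxyphenyl)prop-2-en-1-one F4. Chalcone isomerase in pH 7.5 buffer with a little DMSO then catalyses the intramolecular oxa-Michael addition of 6'-hydroxychalcones to (2S)-flavanones. The route is rejoined at 16.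

**Step 4.** The electron-rich aryl group makes the aldehyde a poor electrophile and raises its own migratory aptitude. A 1,2-aryl shift in place of the 1,2-hydride shift, or simply sluggish addition, may lower the return of 8. The fallback sets out from 6. Addition of the lithium enolate of ethyl acetate (LiN(iPr)2, THF, −78 °C) gives racemic ethyl 3-[3-(tert-butyldimethylsilyloxy)-4-(3-methylbut-2-enyloxy)phenyl]-3-hydroxypropanoate F5. Oxidation of F5 with Dess–Martin periodinane (NaHCO3, CH2Cl2) gives the β-keto ester, and the route is rejoined at 8.

**Step 7.** Loss of the aryl silyl ether during the carbonate hydrolysis of the silyl ester is the likely failure, because aryl silyl ethers are themselves cleaved by carbonate on longer exposure. The fallback avoids the desilylation and resilylation altogether and sets out from 9. Silylation of the secondary hydroxyl of 9 (TBSCl, imidazole, DMF) gives ethyl (3R)-3-(tert-butyldimethylsilyloxy)-3-[3-(tert-butyldimethylsilyloxy)-4-(3-methylbut-2-enyloxy)phenyl]propanoate F6. Neutral ester cleavage of F6 with Me3SnOH in 1,2-dichloroethane at 80 °C, followed by a mildly acidic wash, should spare both silyl ethers. The route is rejoined at 12.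

**Step 1.** Silylation of three equivalent hydroxyls is statistical, so over- and under-silylation and a demanding separation are to be expected. The fallback reverses the order of events and sets out from 12 and 1. Carbodiimide coupling of 12 with a large excess of 1 (DCC, DMAP, THF) gives mainly the mono-ester 3,5-dihydroxyphenyl (3R)-3-(tert-butyldimethylsilyloxy)-3-[3-(tert-butyldimethylsilyloxy)-4-(3-methylbut-2-enyloxy)phenyl]propanoate F7. The excess triol is washed out with water, and acyl migration between the equivalent oxygens is without consequence. Silylation of the two remaining phenols of F7 (TBSCl, imidazole) rejoins the route at 13.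

## Further compounds

F1 | step 9 | (3R)-3-(tert-butyldimethylsilyloxy)-1-[4-hydroxy-2,6-bis(tert-butyldimethylsilyloxy)phenyl]-3-[3-(tert-butyldimethylsilyloxy)-4-(3-methylbut-2-enyloxy)phenyl]propan-1-one | CC(C)=CCOc1ccc([C@@H](CC(=O)c2c(O[Si](C)(C)C(C)(C)C)cc(O)cc2O[Si](C)(C)C(C)(C)C)O[Si](C)(C)C(C)(C)C)cc1O[Si](C)(C)C(C)(C)C
F2 | step 9 | 2-bromo-3,5-bis(tert-butyldimethylsilyloxy)phenol | Oc1cc(O[Si](C)(C)C(C)(C)C)cc(O[Si](C)(C)C(C)(C)C)c1Br
F3 | step 9 | 2-bromo-3,5-bis(tert-butyldimethylsilyloxy)phenyl (3R)-3-(tert-butyldimethylsilyloxy)-3-[3-(tert-butyldimethylsilyloxy)-4-(3-methylbut-2-enyloxy)phenyl]propanoate | CC(C)=CCOc1ccc([C@@H](CC(=O)Oc2cc(O[Si](C)(C)C(C)(C)C)cc(O[Si](C)(C)C(C)(C)C)c2Br)O[Si](C)(C)C(C)(C)C)cc1O[Si](C)(C)C(C)(C)C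
F4 | step 11 | (E)-3-[3-hydroxy-4-(3-methylbut-2-enyloxy)phenyl]-1-(2,4,6-trihydroxyphenyl)prop-2-en-1-one | CC(C)=CCOc1ccc(/C=C/C(=O)c2c(O)cc(O)cc2O)cc1O
F5 | step 4 | ethyl 3-[3-(tert-butyldimethylsilyloxy)-4-(3-methylbut-2-enyloxy)phenyl]-3-hydroxypropanoate (racemic) | CCOC(=O)CC(O)c1ccc(OCC=C(C)C)c(O[Si](C)(C)C(C)(C)C)c1
F6 | step 7 | ethyl (3R)-3-(tert-butyldimethylsilyloxy)-3-[3-(tert-butyldimethylsilyloxy)-4-(3-methylbut-2-enyloxy)phenyl]propanoate | CC(C)=CCOc1ccc([C@@H](CC(=O)OCC)O[Si](C)(C)C(C)(C)C)cc1O[Si](C)(C)C(C)(C)C
F7 | step 1 | 3,5-dihydroxyphenyl (3R)-3-(tert-butyldimethylsilyloxy)-3-[3-(tert-butyldimethylsilyloxy)-4-(3-methylbut-2-enyloxy)phenyl]propanoate | CC(C)=CCOc1ccc([C@@H](CC(=O)Oc2cc(O)cc(O)c2)O[Si](C)(C)C(C)(C)C)cc1O[Si](C)(C)C(C)(C)C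
A1 | alternative 1 | 2-diazo-1-[2-{[3-(tert-butyldimethylsilyloxy)-4-(3-methylbut-2-enyloxy)phenyl]methoxy}-4,6-bis(triisopropylsilyloxy)phenyl]ethanone | [N-]=[N+]=CC(=O)c1c(OCc2ccc(OCC=C(C)C)c(O[Si](C)(C)C(C)(C)C)c2)cc(O[Si](C(C)C)(C(C)C)C(C)C)cc1O[Si](C(C)C)(C(C)C)C(C)C
A2 | alternative 1 | (2S)-2-[3-(tert-butyldimethylsilyloxy)-4-(3-methylbut-2-enyloxy)phenyl]-5,7-bis(triisopropylsilyloxy)-2,3-dihydrochromen-4-one | CC(C)=CCOc1ccc([C@@H]2CC(=O)c3c(O[Si](C(C)C)(C(C)C)C(C)C)cc(O[Si](C(C)C)(C(C)C)C(C)C)cc3O2)cc1O[Si](C)(C)C(C)(C)C
A3 | alternative 2 | 5,7-bis(tert-butyldimethylsilyloxy)chromen-4-one | O=c1ccoc2cc(O[Si](C)(C)C(C)(C)C)cc(O[Si](C)(C)C(C)(C)C)c12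
A4 | alternative 2 | [3-(tert-butyldimethylsilyloxy)-4-(3-methylbut-2-enyloxy)phenyl]boronic acid | CC(C)=CCOc1ccc(B(O)O)cc1O[Si](C)(C)C(C)(C)C
A5 | alternative 2 | (2S)-5,7-bis(tert-butyldimethylsilyloxy)-2-[3-(tert-butyldimethylsilyloxy)-4-(3-methylbut-2-enyloxy)phenyl]-2,3-dihydrochromen-4-one | CC(C)=CCOc1ccc([C@@H]2CC(=O)c3c(O[Si](C)(C)C(C)(C)C)cc(O[Si](C)(C)C(C)(C)C)cc3O2)cc1O[Si](C)(C)C(C)(C)C
A6 | alternative 3 | 1-[2-hydroxy-4,6-bis(tert-butyldimethylsilyloxy)phenyl]ethanone | CC(=O)c1c(O)cc(O[Si](C)(C)C(C)(C)C)cc1O[Si](C)(C)C(C)(C)C
A7 | alternative 3 | methyl (E)-3-[3-(tert-butyldimethylsilyloxy)-4-(3-methylbut-2-enyloxy)phenyl]prop-2-enyl carbonate | COC(=O)OC/C=C/c1ccc(OCC=C(C)C)c(O[Si](C)(C)C(C)(C)C)c1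
A8 | alternative 3 | 1-[2-{(1S)-1-[3-(tert-butyldimethylsilyloxy)-4-(3-methylbut-2-enyloxy)phenyl]prop-2-enyloxy}-4,6-bis(tert-butyldimethylsilyloxy)phenyl]ethanone | CC(=O)c1c(O[C@@H](C=C)c2ccc(OCC=C(C)C)c(O[Si](C)(C)C(C)(C)C)c2)cc(O[Si](C)(C)C(C)(C)C)cc1O[Si](C)(C)C(C)(C)C
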